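If the teal flask is repeated, the thing to watch is how much E each X makes before E stops rising, not the clock.

| setting | teal | grey | flask |
|---|---|---|---|
| G | 0.013 M | 0.013 M | 0.013 M |
| X | 0.02 mol% | 0.013 mol% | 0.02 mol% |
| L | 3.1 µM | 3.1 µM | 3.1 µM |
| temperature | 37 °C | 22 °C | 37 °C |
| remark | the very flask that is asked about, followed so far | run made earlier |  |
| time |  |  | 30 h |

| run | time / h | E / % | G / % |
|---|---|---|---|
| teal | 2.00 | 29.6 | 71.0 |
| teal | 3.00 | 28.7 | 70.5 |
| teal | 5.00 | 29.7 | 71.4 |
| teal | 8.00 | 29.2 | 69.4 |
| teal | 15.0 | 29.5 | 71.3 |
| teal | 25.0 | 28.9 | 70.7 |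
| grey | 0.417 | 12.6 | 87.9 |
| grey | 0.833 | 17.3 | 82.4 |
| grey | 1.33 | 20.8 | 79.7 |
| grey | 2.00 | 21.9 | 78.5 |
| grey | 3.00 | 21.2 | 77.9 |

(scatter of a reading: 0.5 percentage points)

- spring: at 30 h add X, 50.0% of the amount charged, then wait 15 h
- dawn: at 30 h take out 90% of the E then present, then wait 15 h
- winter: at 30 h raise the temperature by 10 K, then wait 15 h
- dusk: change nothing and wait 15 h more

- what is taken out of E is counted as made
- what was read earlier has a scatter of 0.5 percentage points, one standard deviation
- additions bring no volume worth counting

- E, in percent of the G first charged, at 30 h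
- what to do for the largest gain in E; "none" if nothing gains more than 2 percentage points (spring / dawn / winter / dusk / none)
- E present, with what was taken out counted in, in percent of the G first charged, after dawn
- E present, with what was taken out counted in, in percent of the G first charged, after dusk

The teal readings stay flat from 2.00 h to 25.0 h at a mean E of 29.3%, and G makes up the rest. So either G and E stand in balance or X has stopped working. I reckon with the second reading, since L is charged at 1.19 per X in the teal flask, more L than X.

That folds the run into one dimensionless number, the turnover number N, the plateau E divided by the loading of X. In words, it is how many G each X turns into E in its working life. The teal run gives N = 1460. The last two grey readings give a plateau of 21.6% and N = 1660.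

Is one number enough? The grey N applied to the teal loading gives 33.2% against the 29.3% read, a gap well beyond the scatter of 0.5 percentage points. So one number does not carry over from the grey run to the teal flask, and the grey run changes temperature and loading together, which leaves the balance reading open. Still, I commit to lost X. At 30 h the teal flask then stands at 29.3%, and dawn, winter and dusk gain nothing. Spring gains N times the added loading, 15 points. If X is lost at a rate proportional to cL, then with all else held N falls in proportion as cL rises.

The forecast gives 29.3% and chooses dawn, with 47.7% after dawn and 29.3% after dusk: “I take equilibrium as the likelier reading, with X still alive.”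

The flask gives 29.1%, with 29.1% after dawn and 29.1% after dusk. The best choice is spring, which gains 25 points, against my 15 points.

    X → D (k = 0.0210 min⁻¹, Ea = 96.0 kJ mol⁻¹)
    G + X → E + X, rate k2*[G]*[X]/(1 + ([G]/Km2) + ([E]/Kp2)) (1.30 mM, 8.50 mM, k = 1.20 × 10⁵ M⁻¹ min⁻¹, Ea = 41.0 kJ mol⁻¹)
    X → Z (k = 8.90 × 10⁻⁴ min⁻¹, Ea = 288 kJ mol⁻¹)
    X + L → Q (k = 37000 M⁻¹ min⁻¹, Ea = 48.0 kJ mol⁻¹)
    (constants at 37 °C)

By 30.0 h X stands at 0% and L at 36% of its charge, and the added X makes 2540 turnovers against N = 1460. The height of the plateau in this flask comes from X + L to Q acting together with the cG term in the rate of G to E: from E of 29.1% at 30 h, removing the first gives 92.2% and removing the second gives 83.9%. Spring's gain owes part of its size to X + L to Q: without that reaction spring gains 7.2 points, not 25 points.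

In the neighbour flask with cL at 7.8 × 10⁻⁶ M, N scaled by cL gives E of 11.6%. The computed value is 10.6%.

All runs were generated by integration for substances that don't exist; the scatter is artificial.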